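**Plan**

- Retrosynthesis: the C1 silyl ether, the C5 ester and the C13 methylene are removed first; the crotonoyl group is traced back to a propargylic pivalate (1,3-acyloxy shift); the lactone (C6–O, C7–C11) to a ketene [2+2]/Baeyer–Villiger pair on a C6=C7 alkene; C5–O to an epoxide on C5=C6; last, the ring bonds C7–C8 and C10–C1 are cut together.
- Enabling feature: in the cycloheptanone the propanone unit C8–C9(=O)–C10(CH3) lies between C7 and the oxygenated quaternary C1. Ring carbons C7–C6–C5–C1 are therefore a 1-silyloxy-1,3-diene and C8–C9–C10 a 2-silyloxyvinyl carbenoid (from a diazo keto ester).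
- Forward: diene 5 (3 steps) and diazo ester 8 (2 steps) are joined by a tandem cyclopropanation/Cope rearrangement, a formal (4+3) cycloaddition, which gives the seven-membered ring through a transient cyclopropane. The lactone ring follows through a cyclobutanone.
- Helpers: the tert-butyl ester on C8 (carbenoid acceptor) and the C9 silyl enol ether keep C10 locked and make the later diene electron-rich; both go in step 13. The alkynyl pivalate is the masked crotonoyl group, unveiled in step 15.
- Stereochemistry: absolute configuration from the chiral dirhodium catalyst; C1/C10 from the boat Cope transition state and the two alkene geometries; C5 by epoxidation anti to C1–OTBS; C6 and C7 by ketene addition anti to C5–OTES (cis by necessity); the ester centre from (S)-2-methylbutanoic acid. The (S) centre of the butynol is a spectator erased in step 15.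

Key step: step 6

Numbering: target locants are used throughout. Ring: C1 (carbinol), C5, C6, C7, C8, C9 (C=O), C10 (CHCH3). Side chain on C1: C2(=O)–C3=C4–CH3. Lactone: C11 (alpha carbon), C12 (C=O), C13 (=CH2). "Alpha" is the ring face carrying the C1 oxygen, the C6 oxygen, C11 on C7 and the C10 methyl; "beta" is the other face (C5 oxygen, C2 on C1).

Assumption: Rh2(R-PTAD)4 (PTAD = N-phthalimido-(1-adamantyl)acetate) is taken to select the same alkene face as Rh2(S-DOSP)4 (DOSP = N-(4-dodecylphenylsulfonyl)prolinate) does with aryl- and vinyldiazoacetates, which corresponds to cyclopropane 9 as drawn; if the sense is the opposite, Rh2(S-PTAD)4 is used and nothing else changes.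

**Route**

Step 1
Reactants: 1 (S)-but-3-yn-2-ol
Product: 2 (2S)-but-3-yn-2-yl pivalate
Conditions: pivaloyl chloride, pyridine, DMAP (cat.), CH2Cl2, 0 to 23 °C
Reagents that add atoms: pivaloyl chloride, CC(C)(C)C(Cl)=O
Why: Standard O-acylation of a secondary propargylic alcohol with an acid chloride, giving the ester that later migrates in step 15, the stereocentre serving only to keep all intermediates single diastereomers.

Step 2
Reactants: 2 (2S)-but-3-yn-2-yl pivalate; 3 (E)-but-2-enoyl chloride
Product: 4 (2S,6E)-5-oxooct-6-en-3-yn-2-yl pivalate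
Conditions: PdCl2(PPh3)2 (2 mol %), CuI (4 mol %), Et3N, THF, 23 °C
Reagents that add atoms: none
Why: Acyl Sonogashira coupling of an acid chloride with a terminal alkyne should give the alkynyl propenyl ketone directly, the (E) alkene of 3 and the pivalate being untouched.

Step 3
Reactants: 4 (2S,6E)-5-oxooct-6-en-3-yn-2-yl pivalate
Product: 5 (3E,7S)-4-(tert-butyldimethylsilyloxy)octa-1,3-dien-5-yn-7-yl pivalate (OTBS trans to the vinyl group)
Conditions: TBSOTf, Et3N, Et2O, −78 to 0 °C
Reagents that add atoms: tert-butyldimethylsilyl trifluoromethanesulfonate (TBSOTf), CC(C)(C)[Si](C)(C)OS(=O)(=O)C(F)(F)F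
Why: Soft enolisation (O-silylation, then gamma-deprotonation) of an enone that has no alpha' hydrogen gives the 1-silyloxy diene, and the small alkynyl group should favour the s-trans silyloxocarbenium ion and hence the isomer with the vinyl group cis to the alkyne, the (3E) dienol ether that is needed.

Step 4
Reactants: 6 tert-butyl 3-oxopentanoate
Product: 7 tert-butyl 2-diazo-3-oxopentanoate
Conditions: 4-acetamidobenzenesulfonyl azide, Et3N, MeCN, 0 to 23 °C
Reagents that add atoms: 4-acetamidobenzenesulfonyl azide, CC(=O)Nc1ccc(cc1)S(=O)(=O)N=[N+]=[N-]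
Why: Regitz diazo transfer to the active methylene group of a beta-keto ester.

Step 5
Reactants: 7 tert-butyl 2-diazo-3-oxopentanoate
Product: 8 tert-butyl (3Z)-3-(tert-butyldimethylsilyloxy)-2-diazopent-3-enoate
Conditions: TBSOTf, Et3N, CH2Cl2, 0 °C
Reagents that add atoms: tert-butyldimethylsilyl trifluoromethanesulfonate (TBSOTf), CC(C)(C)[Si](C)(C)OS(=O)(=O)C(F)(F)F
Why: Silyl triflate/amine enolisation of the diazo keto ester should give the (Z) silyl enol ether (methyl trans to the bulky diazo ester carbon), the usual geometry of these vinyldiazoacetates.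

Step 6
Reactants: 5 (3E,7S)-4-(tert-butyldimethylsilyloxy)octa-1,3-dien-5-yn-7-yl pivalate; 8 tert-butyl (3Z)-3-(tert-butyldimethylsilyloxy)-2-diazopent-3-enoate
Product: 10 tert-butyl (3S,4R)-2,4-bis(tert-butyldimethylsilyloxy)-3-methyl-4-[(3S)-3-(pivaloyloxy)but-1-ynyl]cyclohepta-1,5-diene-1-carboxylate (C1–OTBS and C10–CH3 cis, both alpha), via cis-divinylcyclopropane 9 (not isolated)
Conditions: Rh2(R-PTAD)4 (1 mol %), hexanes, slow addition of 8 at 23 °C, then 60 °C
Reagents that add atoms: none
Why: The dirhodium carbenoid formed from 8 by loss of N2 cyclopropanates the terminal C7=C6 bond of 5 (C8–C7 and C8–C6 formed) with its vinyl group cis to the dienyl substituent, and the cis-divinylcyclopropane 9 then undergoes a [3,3] Cope shift that breaks C8–C6 and forms C10–C1, so that the ring bonds C8–C7 and C10–C1 arise in one operation. The closest known reaction type is the tandem cyclopropanation/Cope rearrangement (formal (4+3) cycloaddition) of 2-silyloxyvinyldiazoacetates with 1-oxygenated buta-1,3-dienes under chiral dirhodium tetracarboxylate catalysis. The three-membered ring closes by concerted asynchronous [2+1] carbene transfer and the seven-membered ring by the ring-expanding sigmatropic shift through a boat transition state. In that boat the substituents that lie trans to the cyclopropane on the two vinyl termini (OTBS on C1 from the (3E) dienol ether, methyl on C10 from the (Z) enol ether) come out cis, which sets the C1/C10 relative configuration, while the absolute configuration is set by catalyst-controlled face selection in the cyclopropanation and passed on stereospecifically. The step needs site selectivity for the monosubstituted alkene over the enol ether double bond and the hindered alkyne, and carbenoid rather than vinylogous reactivity: the first is secured by attack at the unhindered diene terminus with positive charge delocalised onto the C1 oxygen, the second by the silyloxy group on the carbenoid and the hydrocarbon solvent. The slim alkynyl group is the substituent that points inward at C1 in the boat, so the rearrangement should proceed on gentle warming.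

Step 7
Reactants: 10 tert-butyl (3S,4R)-2,4-bis(tert-butyldimethylsilyloxy)-3-methyl-4-[(3S)-3-(pivaloyloxy)but-1-ynyl]cyclohepta-1,5-diene-1-carboxylate
Product: 11 the 5,6-beta-epoxide of 10
Conditions: mCPBA, NaHCO3, CH2Cl2, 0 °C
Reagents that add atoms: 3-chloroperbenzoic acid (mCPBA), OOC(=O)c1cccc(Cl)c1
Why: Prilezhaev epoxidation should take the isolated cis C5=C6 alkene, the push-pull tetrasubstituted enol ether (a vinylogous carbonate) and the alkyne being far less nucleophilic, and attack anti to the bulky tertiary OTBS on C1 (syn to the slim alkynyl group) places the oxygen on the beta face, which sets C5.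

Step 8
Reactants: 11 the 5,6-beta-epoxide of 10
Product: 12 tert-butyl 2,4-bis(tert-butyldimethylsilyloxy)-3-methyl-4-[(3S)-3-(pivaloyloxy)but-1-ynyl]-5-(triethylsilyloxy)cyclohepta-1,6-diene-1-carboxylate (C5–OTES beta; C6=C7 conjugated with the C8=C9 enol ether)
Conditions: TESOTf, DBU, toluene, −40 to 23 °C
Reagents that add atoms: triethylsilyl trifluoromethanesulfonate (TESOTf), CC[Si](CC)(CC)OS(=O)(=O)C(F)(F)F
Why: Silyl triflate/amidine isomerisation of an epoxide to an allylic silyl ether: only C7 carries hydrogen next to the epoxide (C1 is quaternary), so anti elimination across C6–C7 gives the conjugated diene and leaves the beta C5–O bond untouched.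

Step 9
Reactants: 12 tert-butyl 2,4-bis(tert-butyldimethylsilyloxy)-3-methyl-4-[(3S)-3-(pivaloyloxy)but-1-ynyl]-5-(triethylsilyloxy)cyclohepta-1,6-diene-1-carboxylate
Product: 13 dichlorocyclobutanone, the ketene adduct across C6=C7 on the alpha face (C12=O bonded to C6, C11Cl2 bonded to C7)
Conditions: Cl3CCOCl, zinc–copper couple Zn(Cu), DME/Et2O, 0 to 23 °C
Reagents that add atoms: trichloroacetyl chloride, ClC(=O)C(Cl)(Cl)Cl
Why: [2+2] cycloaddition of dichloroketene to the terminal double bond of a 1-silyloxy diene, in which the ketene carbonyl carbon bonds to the nucleophilic terminus C6 and CCl2 to C7 (allyl cation stabilised by the C9 silyloxy group), suprafacially and anti to the adjacent beta C5–OTES group, which sets C6 and C7 with both new bonds alpha.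

Step 10
Reactants: 13 dichlorocyclobutanone
Product: 14 cyclobutanone (C11H2) fused cis at C6–C7
Conditions: Zn(Cu), NH4Cl, MeOH, 23 °C
Reagents that add atoms: none
Why: Reductive dechlorination of an alpha,alpha-dichlorocyclobutanone with zinc under buffered conditions, which touches no stereocentre.

Step 11
Reactants: 14 cyclobutanone fused cis at C6–C7
Product: 15 cis-fused gamma-lactone (C6–O–C12(=O)–C11H2–C7; C5–OTES beta; C8 ester and C9 silyl enol ether in place)
Conditions: mCPBA, NaHCO3, CH2Cl2, 0 °C
Reagents that add atoms: 3-chloroperbenzoic acid (mCPBA), OOC(=O)c1cccc(Cl)c1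
Why: Baeyer–Villiger oxidation of the strained cyclobutanone, far faster than any reaction of the other groups, with migration of the more substituted ring carbon C6 with retention, so that the lactone oxygen on C6 is alpha and cis to C11.

Step 12
Reactants: 15 cis-fused gamma-lactone
Product: 18 alpha-methylene lactone (C11=C13H2; other groups as in 15), via Mannich base 16 (not isolated), via ammonium iodide 17 (not isolated)
Conditions: LiN(iPr)2 (LDA), THF, −78 °C; CH2=NMe2+ I−, −78 to 0 °C; MeI, MeOH, 23 °C; aq NaHCO3, CH2Cl2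
Reagents that add atoms: Eschenmoser's salt (N,N-dimethylmethyleneiminium iodide), C=[N+](C)C.[I-]
Why: Mannich reaction of the lactone enolate with Eschenmoser's salt, N-methylation and Hofmann-type elimination is the standard alpha-methylenation of gamma-butyrolactones, and here the ketone is still masked and the other carbonyl groups (pivalate, vinylogous carbonate) have no alpha hydrogen.

Step 13
Reactants: 18 alpha-methylene lactone
Product: 20 hydroxy ketone (C5–OH beta, C9=O, C8H2, C1–OTBS alpha, alkynyl pivalate and methylene lactone intact), via beta-keto acid 19 (not isolated)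
Conditions: TFA, CH2Cl2, H2O (2 equiv), 0 to 23 °C
Reagents that add atoms: none
Why: Acidolysis protonates the silyl enol ether at C8 (so C10 is not enolised), cleaves the tert-butyl ester and the secondary TES ether, and the beta-keto acid loses CO2, while the tertiary TBS ether and the pivalate should survive.

Step 14
Reactants: 20 hydroxy ketone; 21 (S)-2-methylbutanoic acid
Product: 22 the C5 (S)-2-methylbutanoate of 20
Conditions: DCC, DMAP, CH2Cl2, 0 to 23 °C
Reagents that add atoms: none
Why: Steglich esterification of the only free hydroxyl group with the enantiopure acid, which brings in the side-chain stereocentre unchanged.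

Step 15
Reactants: 22 the C5 (S)-2-methylbutanoate of 20
Product: 24 the C1 O-TBS ether of the target (C1–C(=O)–CH=CH–CH3, E), via allenyl pivalate 23 (not isolated)
Conditions: Ph3PAuNTf2 (2 mol %), 2-butanone/H2O, 23 °C
Reagents that add atoms: none
Why: Gold-catalysed 1,3-acyloxy shift ([3,3] rearrangement) of the propargylic pivalate to the allenyl pivalate and its hydrolysis in the wet solvent (a Meyer–Schuster-type outcome) should give the (E) enone with the carbonyl on C2, whose oxygen is the migrated pivalate oxygen while water only takes up the pivaloyl group, and the silyl ether on C1 keeps the tertiary oxygen from cyclising onto the allene.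

Step 16
Reactants: 24 the C1 O-TBS ether of the target
Product: 25 the target, CNP0153197.2
Conditions: HF·pyridine, THF, 0 to 23 °C
Reagents that add atoms: none
Why: Fluoride cleavage of the tertiary silyl ether under weakly acidic conditions, which should avoid retro-aldol cleavage of the beta-hydroxy ketone and conjugate addition to the enone and the methylene lactone.

**Compound list**

1 | (S)-but-3-yn-2-ol | C[C@H](O)C#C | starting material
2 | (2S)-but-3-yn-2-yl pivalate | C[C@H](OC(=O)C(C)(C)C)C#C | intermediate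
3 | (E)-but-2-enoyl chloride | C/C=C/C(Cl)=O | starting material
4 | (2S,6E)-5-oxooct-6-en-3-yn-2-yl pivalate | C/C=C/C(=O)C#C[C@H](C)OC(=O)C(C)(C)C | intermediate
5 | (3E,7S)-4-(tert-butyldimethylsilyloxy)octa-1,3-dien-5-yn-7-yl pivalate | C=C/C=C(/O[Si](C)(C)C(C)(C)C)C#C[C@H](C)OC(=O)C(C)(C)C | intermediate
6 | tert-butyl 3-oxopentanoate | CCC(=O)CC(=O)OC(C)(C)C | starting material
7 | tert-butyl 2-diazo-3-oxopentanoate | CCC(=O)C(=[N+]=[N-])C(=O)OC(C)(C)C | intermediate
8 | tert-butyl (3Z)-3-(tert-butyldimethylsilyloxy)-2-diazopent-3-enoate | C/C=C(\O[Si](C)(C)C(C)(C)C)C(=[N+]=[N-])C(=O)OC(C)(C)C | intermediate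
9 | tert-butyl (1S,2R)-1-[(1Z)-1-(tert-butyldimethylsilyloxy)prop-1-enyl]-2-[(1E,5S)-2-(tert-butyldimethylsilyloxy)-5-(pivaloyloxy)hex-1-en-3-ynyl]cyclopropane-1-carboxylate (cis-divinylcyclopropane) | [C@]1(C(=O)OC(C)(C)C)(/C(O[Si](C)(C)C(C)(C)C)=C/C)C[C@@H]1/C=C(/O[Si](C)(C)C(C)(C)C)C#C[C@H](C)OC(=O)C(C)(C)C | intermediate (not isolated)
10 | tert-butyl (3S,4R)-2,4-bis(tert-butyldimethylsilyloxy)-3-methyl-4-[(3S)-3-(pivaloyloxy)but-1-ynyl]cyclohepta-1,5-diene-1-carboxylate | [C@@]1(O[Si](C)(C)C(C)(C)C)(C#C[C@H](C)OC(=O)C(C)(C)C)C=CCC(C(=O)OC(C)(C)C)=C(O[Si](C)(C)C(C)(C)C)[C@@H]1C | intermediate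
11 | 5,6-beta-epoxide of 10 | [C@@]1(O[Si](C)(C)C(C)(C)C)(C#C[C@H](C)OC(=O)C(C)(C)C)[C@H]2O[C@H]2CC(C(=O)OC(C)(C)C)=C(O[Si](C)(C)C(C)(C)C)[C@@H]1C | intermediate
12 | tert-butyl 2,4-bis(tert-butyldimethylsilyloxy)-3-methyl-4-[(3S)-3-(pivaloyloxy)but-1-ynyl]-5-(triethylsilyloxy)cyclohepta-1,6-diene-1-carboxylate (C5–OTES beta) | [C@@]1(O[Si](C)(C)C(C)(C)C)(C#C[C@H](C)OC(=O)C(C)(C)C)[C@@H](O[Si](CC)(CC)CC)C=CC(C(=O)OC(C)(C)C)=C(O[Si](C)(C)C(C)(C)C)[C@@H]1C | intermediate
13 | dichlorocyclobutanone, alpha-face ketene adduct across C6=C7 | [C@@]1(O[Si](C)(C)C(C)(C)C)(C#C[C@H](C)OC(=O)C(C)(C)C)[C@@H](O[Si](CC)(CC)CC)[C@@H]2C(=O)C(Cl)(Cl)[C@@H]2C(C(=O)OC(C)(C)C)=C(O[Si](C)(C)C(C)(C)C)[C@@H]1C | intermediate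
14 | cyclobutanone fused cis at C6–C7 | [C@@]1(O[Si](C)(C)C(C)(C)C)(C#C[C@H](C)OC(=O)C(C)(C)C)[C@@H](O[Si](CC)(CC)CC)[C@@H]2C(=O)C[C@@H]2C(C(=O)OC(C)(C)C)=C(O[Si](C)(C)C(C)(C)C)[C@@H]1C | intermediate
15 | cis-fused gamma-lactone (C6–O, C7–C11H2) | [C@@]1(O[Si](C)(C)C(C)(C)C)(C#C[C@H](C)OC(=O)C(C)(C)C)[C@@H](O[Si](CC)(CC)CC)[C@@H]2OC(=O)C[C@@H]2C(C(=O)OC(C)(C)C)=C(O[Si](C)(C)C(C)(C)C)[C@@H]1C | intermediate
16 | alpha-(dimethylaminomethyl) lactone (Mannich base of 15, C11 epimers) | [C@@]1(O[Si](C)(C)C(C)(C)C)(C#C[C@H](C)OC(=O)C(C)(C)C)[C@@H](O[Si](CC)(CC)CC)[C@@H]2OC(=O)C(CN(C)C)[C@@H]2C(C(=O)OC(C)(C)C)=C(O[Si](C)(C)C(C)(C)C)[C@@H]1C | intermediate (not isolated)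
17 | alpha-(trimethylammoniomethyl) lactone iodide | [C@@]1(O[Si](C)(C)C(C)(C)C)(C#C[C@H](C)OC(=O)C(C)(C)C)[C@@H](O[Si](CC)(CC)CC)[C@@H]2OC(=O)C(C[N+](C)(C)C)[C@@H]2C(C(=O)OC(C)(C)C)=C(O[Si](C)(C)C(C)(C)C)[C@@H]1C.[I-] | intermediate (not isolated)
18 | alpha-methylene lactone with C8 ester and C9 silyl enol ether | [C@@]1(O[Si](C)(C)C(C)(C)C)(C#C[C@H](C)OC(=O)C(C)(C)C)[C@@H](O[Si](CC)(CC)CC)[C@@H]2OC(=O)C(=C)[C@@H]2C(C(=O)OC(C)(C)C)=C(O[Si](C)(C)C(C)(C)C)[C@@H]1C | intermediate
19 | beta-keto acid (C8–CO2H, C9=O, C5–OH) | [C@@]1(O[Si](C)(C)C(C)(C)C)(C#C[C@H](C)OC(=O)C(C)(C)C)[C@@H](O)[C@@H]2OC(=O)C(=C)[C@@H]2C(C(O)=O)C(=O)[C@@H]1C | intermediate (not isolated)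
20 | hydroxy ketone (C5–OH beta, C9=O, C1–OTBS, alkynyl pivalate) | [C@@]1(O[Si](C)(C)C(C)(C)C)(C#C[C@H](C)OC(=O)C(C)(C)C)[C@@H](O)[C@@H]2OC(=O)C(=C)[C@@H]2CC(=O)[C@@H]1C | intermediate
21 | (S)-2-methylbutanoic acid | CC[C@H](C)C(=O)O | starting material
22 | C5 (S)-2-methylbutanoate of 20 | [C@@]1(O[Si](C)(C)C(C)(C)C)(C#C[C@H](C)OC(=O)C(C)(C)C)[C@@H](OC(=O)[C@@H](C)CC)[C@@H]2OC(=O)C(=C)[C@@H]2CC(=O)[C@@H]1C | intermediate
23 | allenyl pivalate (C2(OPiv)=C3=C4H–CH3 on C1) | [C@@]1(O[Si](C)(C)C(C)(C)C)(C(OC(=O)C(C)(C)C)=C=CC)[C@@H](OC(=O)[C@@H](C)CC)[C@@H]2OC(=O)C(=C)[C@@H]2CC(=O)[C@@H]1C | intermediate (not isolated)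
24 | C1 O-TBS ether of the target | [C@@]1(O[Si](C)(C)C(C)(C)C)(C(=O)/C=C/C)[C@@H](OC(=O)[C@@H](C)CC)[C@@H]2OC(=O)C(=C)[C@@H]2CC(=O)[C@@H]1C | intermediate
25 | CNP0153197.2 | C=C1C(=O)O[C@@H]2[C@H]1CC(=O)[C@H](C)[C@@](O)(C(=O)/C=C/C)[C@H]2OC(=O)[C@@H](C)CC | target

**Step count and risks**

Total step count: 16. Longest linear sequence: 14 steps (1 → 2 → 4 → 5 → 10 → … → 25).

Steps most likely to fail:

Step 9. The zinc chloride formed may ionise the allylic C5–OTES group of the dienol ether (vinylogous loss of silanol), the ketene may add to the alkyne, the donor-substituted cyclobutanone may reopen, or face selectivity may be poor. The fallback sets out from 12 and comes back at 20. Vinylogous Rubottom oxidation with dimethyldioxirane (epoxidation of the terminal C6=C7 bond of the silyl dienol ether anti to C5–OTES, then loss of silicon) gives the gamma-hydroxy alkylidene beta-keto ester F1. Esterification of its C6 hydroxyl with diethylphosphonoacetic acid (DCC, DMAP) gives the phosphonoacetate F2. Cs2CO3 in MeCN then triggers an intramolecular Michael addition to C7 (5-exo, cis-fused of necessity) to give the alpha-phosphono lactone beta-keto ester F3. TFA removes the tert-butyl ester (with decarboxylation) and the TES ether to give the alpha-phosphono lactone hydroxy ketone F4. A Horner–Wadsworth–Emmons reaction with aqueous formaldehyde and K2CO3 then gives 20.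

Step 6. Face selection by the catalyst may be insufficient with this new diene, or the polarised cyclopropanation may divert into a [3+2] annulation. The fallback sets out from 5 and 7 and comes back at 10. The acceptor/acceptor carbenoid from 7 (Rh2(S-NTTL)4, NTTL = N-1,8-naphthalimido-tert-leucinate, CH2Cl2) cyclopropanates the terminal alkene of 5 to the acylcyclopropane F5. TBSOTf/Et3N converts its ketone into the (Z) silyl enol ether, which is 9 or its trans isomer. Heating in toluene (trans-to-cis equilibration by reversible ring opening, then Cope rearrangement) leads to 10. Because 5 carries the (S) pivalate centre, the two facial series are diastereomers and can be separated if induction is incomplete.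

Step 8. The silyl triflate may open other Lewis-acid pathways: a 1,2-hydride shift to a ketone, or attack of the enol ether carbon on the activated epoxide. The fallback sets out from 11 and comes back at 12. Phenylselenide (from PhSeSePh and NaBH4, EtOH) opens the epoxide at the less hindered C6 to give the hydroxy selenide F6. Oxidation with H2O2/pyridine and selenoxide syn elimination away from the oxygen, toward C7, gives the allylic alcohol F7. Silylation with TESCl and imidazole gives 12.

Further compounds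
F1 | step 9 | gamma-hydroxy alkylidene beta-keto ester (C6–OH alpha, C7=C8, C9=O) | [C@@]1(O[Si](C)(C)C(C)(C)C)(C#C[C@H](C)OC(=O)C(C)(C)C)[C@@H](O[Si](CC)(CC)CC)[C@H](O)C=C(C(=O)OC(C)(C)C)C(=O)[C@@H]1C
F2 | step 9 | C6 diethylphosphonoacetate of F1 | [C@@]1(O[Si](C)(C)C(C)(C)C)(C#C[C@H](C)OC(=O)C(C)(C)C)[C@@H](O[Si](CC)(CC)CC)[C@H](OC(=O)CP(=O)(OCC)OCC)C=C(C(=O)OC(C)(C)C)C(=O)[C@@H]1C
F3 | step 9 | alpha-phosphono lactone beta-keto ester | [C@@]1(O[Si](C)(C)C(C)(C)C)(C#C[C@H](C)OC(=O)C(C)(C)C)[C@@H](O[Si](CC)(CC)CC)[C@@H]2OC(=O)C(P(=O)(OCC)OCC)[C@@H]2C(C(=O)OC(C)(C)C)C(=O)[C@@H]1C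
F4 | step 9 | alpha-phosphono lactone hydroxy ketone | [C@@]1(O[Si](C)(C)C(C)(C)C)(C#C[C@H](C)OC(=O)C(C)(C)C)[C@@H](O)[C@@H]2OC(=O)C(P(=O)(OCC)OCC)[C@@H]2CC(=O)[C@@H]1C
F5 | step 6 | acylcyclopropane, tert-butyl 1-propanoyl-2-[(1E,5S)-2-(tert-butyldimethylsilyloxy)-5-(pivaloyloxy)hex-1-en-3-ynyl]cyclopropane-1-carboxylate | CCC(=O)C1(C(=O)OC(C)(C)C)C[C@@H]1/C=C(/O[Si](C)(C)C(C)(C)C)C#C[C@H](C)OC(=O)C(C)(C)C
F6 | step 8 | hydroxy selenide (C5–OH beta, C6–SePh alpha) | [C@@]1(O[Si](C)(C)C(C)(C)C)(C#C[C@H](C)OC(=O)C(C)(C)C)[C@@H](O)[C@H]([Se]c2ccccc2)CC(C(=O)OC(C)(C)C)=C(O[Si](C)(C)C(C)(C)C)[C@@H]1C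
F7 | step 8 | allylic alcohol (C5–OH beta, C6=C7) | [C@@]1(O[Si](C)(C)C(C)(C)C)(C#C[C@H](C)OC(=O)C(C)(C)C)[C@@H](O)C=CC(C(=O)OC(C)(C)C)=C(O[Si](C)(C)C(C)(C)C)[C@@H]1C
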